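## Retrosynthetic overview

1. The target is a 2S,2″S biflavanone. Unit 1 is the 5,7-dihydroxyflavanone and unit 2 the 5-hydroxy-7-methoxyflavanone, joined from C3′ of ring B of unit 1 to C8 of ring A of unit 2. The last operation is hydrogenolysis of five benzyl ethers (18 → 19).
2. Ring C of unit 1 is cut at O1–C2 and C2–C3. Aldehyde 13, which carries all of unit 2, and β-keto ester 15 are united in one flask by Knoevenagel condensation, catalyst-controlled oxa-Michael closure and decarboxylation.
3. Enabling feature: in unit 1 the O1–C2 bond lies β to the C4 ketone and C3 is a CH2 next to C4=O. C3 can therefore carry a temporary CO2tBu that makes it the Knoevenagel carbon, doubly activates C2 for 6-endo attack by the ring A phenol, gives the catalyst a two-point handle, and leaves as isobutene and CO2.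
4. Ring C of unit 2 is made earlier by the same sequence (8 + 9). The biaryl bond comes from a Suzuki–Miyaura coupling of iodoacetophenone 3 with boronate 6, before any stereocentre exists.
5. Ring order: purchased benzene rings → biaryl → ring C of unit 2 → ring C of unit 1 (last).

Key step: step 9

Assumption: the 3,5-bis(trifluoromethyl)phenyl thiourea of 9-amino-9-deoxy-epi-quinidine is taken as the pseudoenantiomer that gives 2S flavanones; if a test on the parent 2-phenyl system shows the opposite sense, the epi-quinine analogue is used in steps 7 and 9 with no other change.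

Remark: rotation about the C8–C3′ biaryl axis (three small oxygen ortho substituents) is taken to be fast at room temperature, so no axial configuration has to be set.

## Route

Step 1
Reactants: 1 1-(2,6-dihydroxy-4-methoxyphenyl)ethanone
Product: 2 1-[2-(benzyloxy)-6-hydroxy-4-methoxyphenyl]ethanone
Conditions: BnBr (1.05 equiv), K2CO3 (1.2 equiv), acetone, reflux
Reagents that add atoms: benzyl bromide, BrCc1ccccc1
Why: Williamson ether synthesis on a symmetric diol, in which the second hydroxyl stays hydrogen-bonded to the ketone after the first alkylation, so monobenzylation should stop cleanly.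

Step 2
Reactants: 2 1-[2-(benzyloxy)-6-hydroxy-4-methoxyphenyl]ethanone
Product: 3 1-[6-(benzyloxy)-2-hydroxy-3-iodo-4-methoxyphenyl]ethanone
Conditions: NIS (1.05 equiv), CF3CO2H (10 mol%), MeCN, 0 °C to rt
Reagents that add atoms: N-iodosuccinimide, O=C1CCC(=O)N1I
Why: Electrophilic aromatic iodination, expected at C3′ (ortho to the free phenol, para to the benzyloxy group) because C5′ is wedged between OMe and OBn, in line with the known 3′-halogenation of 2′-hydroxy-4′,6′-dialkoxyacetophenones.

Step 3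
Reactants: 4 4-(benzyloxy)-3-bromobenzaldehyde
Product: 5 2-[4-(benzyloxy)-3-bromophenyl]-1,3-dioxolane
Conditions: ethylene glycol (3 equiv), TsOH·H2O (cat.), toluene, reflux, Dean–Stark
Reagents that add atoms: ethylene glycol, OCCO
Why: Acid-catalysed acetalisation with azeotropic removal of water masks the aldehyde so that it cannot compete in the later condensation that builds unit 2.

Step 4
Reactants: 5 2-[4-(benzyloxy)-3-bromophenyl]-1,3-dioxolane
Product: 6 2-[2-(benzyloxy)-5-(1,3-dioxolan-2-yl)phenyl]-4,4,5,5-tetramethyl-1,3,2-dioxaborolane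
Conditions: B2pin2 (1.2 equiv), PdCl2(dppf) (3 mol%), KOAc (3 equiv), 1,4-dioxane, 90 °C
Reagents that add atoms: bis(pinacolato)diboron, CC1(C)OB(OC1(C)C)B1OC(C)(C)C(C)(C)O1
Why: Miyaura borylation of an aryl bromide under weakly basic KOAc conditions, which the acetal and the benzyl ether tolerate.

Step 5
Reactants: 3 1-[6-(benzyloxy)-2-hydroxy-3-iodo-4-methoxyphenyl]ethanone; 6 2-[2-(benzyloxy)-5-(1,3-dioxolan-2-yl)phenyl]-4,4,5,5-tetramethyl-1,3,2-dioxaborolane
Product: 7 1-{6-(benzyloxy)-3-[2-(benzyloxy)-5-(1,3-dioxolan-2-yl)phenyl]-2-hydroxy-4-methoxyphenyl}ethanone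
Conditions: Pd(OAc)2 (5 mol%), SPhos (10 mol%), K3PO4 (3 equiv), toluene/H2O 10:1, 90 °C
Reagents that add atoms: none
Why: Suzuki–Miyaura coupling with an SPhos-ligated zerovalent palladium catalyst suited to a doubly ortho-substituted iodide bearing a free phenoxide, run before any stereocentre exists so that base and heat cannot erode configuration.

Step 6
Reactants: 7 1-{6-(benzyloxy)-3-[2-(benzyloxy)-5-(1,3-dioxolan-2-yl)phenyl]-2-hydroxy-4-methoxyphenyl}ethanone
Product: 8 tert-butyl 3-{6-(benzyloxy)-3-[2-(benzyloxy)-5-(1,3-dioxolan-2-yl)phenyl]-2-hydroxy-4-methoxyphenyl}-3-oxopropanoate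
Conditions: LiN(SiMe3)2 (3.3 equiv), THF, −78 °C; then Boc2O (1.1 equiv), −78 to 0 °C; AcOH quench
Reagents that add atoms: di-tert-butyl dicarbonate, CC(C)(C)OC(=O)OC(=O)OC(C)(C)C
Why: Crossed Claisen-type C-acylation of the phenoxide/enolate dianion at the unhindered methyl carbon, with the third equivalent of base storing the product as its enolate; any aryl carbonate formed at oxygen should converge on 8 by a Baker–Venkataraman-type O-to-C transfer.

Step 7
Reactants: 8 tert-butyl 3-{6-(benzyloxy)-3-[2-(benzyloxy)-5-(1,3-dioxolan-2-yl)phenyl]-2-hydroxy-4-methoxyphenyl}-3-oxopropanoate; 9 4-(benzyloxy)benzaldehyde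
Product: 13 4-(benzyloxy)-3-[(2S)-5-(benzyloxy)-2-[4-(benzyloxy)phenyl]-7-methoxy-4-oxo-3,4-dihydro-2H-chromen-8-yl]benzaldehyde, via alkylidene β-keto ester 10 (not isolated), via chromanone-3-carboxylate 11 (not isolated), via dioxolane-protected flavanone 12 (not isolated)
Conditions: piperidine (20 mol%), AcOH (20 mol%), 4 Å MS, toluene, rt; then epi-quinidine thiourea catalyst (10 mol%), −25 °C; then TsOH·H2O (2 equiv), 80 °C; then THF/H2O, rt
Reagents that add atoms: water, O
Why: Knoevenagel condensation of 8 with 9 gives the alkylidene, the cinchona thiourea then delivers the only free phenol to the benzylidene carbon in a 6-endo-trig oxa-Michael addition in which the catalyst, hydrogen-bonded to the β-keto ester, selects the face that makes C2 of unit 2 S, and TsOH finally removes the tert-butyl ester as isobutene and CO2 and, once water is added, hydrolyses the dioxolane; the benzyl ether on the other ortho oxygen guarantees closure to the 8-aryl and not the 6-aryl flavanone.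

Step 8
Reactants: 14 1-[2,4-bis(benzyloxy)-6-hydroxyphenyl]ethanone
Product: 15 tert-butyl 3-[2,4-bis(benzyloxy)-6-hydroxyphenyl]-3-oxopropanoate
Conditions: LiN(SiMe3)2 (3.3 equiv), THF, −78 °C; then Boc2O (1.1 equiv), −78 to 0 °C; AcOH quench
Reagents that add atoms: di-tert-butyl dicarbonate, CC(C)(C)OC(=O)OC(=O)OC(C)(C)C
Why: The same Claisen-type C-tert-butoxycarbonylation of the ketone enolate as in step 6, on a simpler substrate whose single free phenol is the future O1 of unit 1.

Step 9
Reactants: 13 4-(benzyloxy)-3-[(2S)-5-(benzyloxy)-2-[4-(benzyloxy)phenyl]-7-methoxy-4-oxo-3,4-dihydro-2H-chromen-8-yl]benzaldehyde; 15 tert-butyl 3-[2,4-bis(benzyloxy)-6-hydroxyphenyl]-3-oxopropanoate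
Product: 18 (2S)-5,7-bis(benzyloxy)-2-{4-(benzyloxy)-3-[(2S)-5-(benzyloxy)-2-[4-(benzyloxy)phenyl]-7-methoxy-4-oxo-3,4-dihydro-2H-chromen-8-yl]phenyl}-2,3-dihydro-4H-chromen-4-one, via alkylidene β-keto ester 16 (not isolated), via chromanone-3-carboxylate 17 (not isolated)
Conditions: piperidine (20 mol%), AcOH (20 mol%), 4 Å MS, toluene, rt to 40 °C; then epi-quinidine thiourea catalyst (10 mol%), −25 °C; then TsOH·H2O (2 equiv), 80 °C
Reagents that add atoms: none
Why: Piperidinium acetate condenses the aldehyde of 13 with the doubly activated CH2 of 15 (Knoevenagel condensation) to give alkylidene 16, whose chelated phenol is expected to stay open under this buffer; the bifunctional thiourea then binds the β-keto ester through two hydrogen bonds while its quinuclidine nitrogen deprotonates the single free phenol, which adds to the benzylidene carbon in a 6-endo-trig oxa-Michael closure of ring C of unit 1 (O1–C2 bond), and TsOH finally cleaves the tert-butyl ester with loss of isobutene and CO2. The closest known reaction type is the thiourea-catalysed enantioselective cyclisation of alkylidene β-keto esters to flavanones with decarboxylation in the same flask. The new C2 centre should be set S by the catalyst, which shields one face of the acceptor; the existing 2S centre of unit 2 is remote, beyond a freely rotating biaryl axis, so no substrate mismatch is expected. The transient C3 centre is erased on decarboxylation and the geometric isomers of such doubly activated alkenes interconvert under the amines, so the E/Z mixture and both C3 epimers should be funnelled into one product. The step needs condensation at the β-keto ester and not at C3 of the unit 2 ketone (secured by the far higher acidity of the 1,3-dicarbonyl), attack by one oxygen only (secured by the benzyl ethers that leave a single phenol free) and no lactonisation to a 4-hydroxycoumarin (secured by the bulky tert-butyl ester). The unit 2 stereocentre has already met the same amine, catalyst and acid in step 7 and should survive them again, and a minor 2R epimer would be a diastereomer of 18 that can be removed by chromatography or crystallisation, which should also raise the enantiomeric purity of the 2S,2″S product.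

Step 10
Reactants: 18 (2S)-5,7-bis(benzyloxy)-2-{4-(benzyloxy)-3-[(2S)-5-(benzyloxy)-2-[4-(benzyloxy)phenyl]-7-methoxy-4-oxo-3,4-dihydro-2H-chromen-8-yl]phenyl}-2,3-dihydro-4H-chromen-4-one
Product: 19 (2S)-5,7-dihydroxy-2-{4-hydroxy-3-[(2S)-5-hydroxy-2-(4-hydroxyphenyl)-7-methoxy-4-oxo-3,4-dihydro-2H-chromen-8-yl]phenyl}-2,3-dihydro-4H-chromen-4-one
Conditions: H2 (1 atm), 10% Pd/C, THF/MeOH, rt
Reagents that add atoms: none
Why: Hydrogenolysis of the five benzyl aryl ethers on palladium under neutral conditions, which should spare the hydrogen-bonded aryl ketones, the methyl ether and both C2 centres (labile only to acid or base through retro-oxa-Michael opening), the reaction being stopped after uptake of five equivalents to avoid cleavage of the benzylic O1–C2 bonds.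

## Compound list

1 | 1-(2,6-dihydroxy-4-methoxyphenyl)ethanone | CC(=O)c1c(O)cc(OC)cc1O | starting material
2 | 1-[2-(benzyloxy)-6-hydroxy-4-methoxyphenyl]ethanone | CC(=O)c1c(O)cc(OC)cc1OCc1ccccc1 | intermediate
3 | 1-[6-(benzyloxy)-2-hydroxy-3-iodo-4-methoxyphenyl]ethanone | CC(=O)c1c(O)c(I)c(OC)cc1OCc1ccccc1 | intermediate
4 | 4-(benzyloxy)-3-bromobenzaldehyde | O=Cc1ccc(OCc2ccccc2)c(Br)c1 | starting material
5 | 2-[4-(benzyloxy)-3-bromophenyl]-1,3-dioxolane | Brc1cc(C2OCCO2)ccc1OCc1ccccc1 | intermediate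
6 | 2-[2-(benzyloxy)-5-(1,3-dioxolan-2-yl)phenyl]-4,4,5,5-tetramethyl-1,3,2-dioxaborolane | CC1(C)OB(OC1(C)C)c1cc(C2OCCO2)ccc1OCc1ccccc1 | intermediate
7 | 1-{6-(benzyloxy)-3-[2-(benzyloxy)-5-(1,3-dioxolan-2-yl)phenyl]-2-hydroxy-4-methoxyphenyl}ethanone | CC(=O)c1c(O)c(-c2cc(C3OCCO3)ccc2OCc2ccccc2)c(OC)cc1OCc1ccccc1 | intermediate
8 | tert-butyl 3-{6-(benzyloxy)-3-[2-(benzyloxy)-5-(1,3-dioxolan-2-yl)phenyl]-2-hydroxy-4-methoxyphenyl}-3-oxopropanoate | CC(C)(C)OC(=O)CC(=O)c1c(O)c(-c2cc(C3OCCO3)ccc2OCc2ccccc2)c(OC)cc1OCc1ccccc1 | intermediate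
9 | 4-(benzyloxy)benzaldehyde | O=Cc1ccc(OCc2ccccc2)cc1 | starting material
10 | tert-butyl 2-{6-(benzyloxy)-3-[2-(benzyloxy)-5-(1,3-dioxolan-2-yl)phenyl]-2-hydroxy-4-methoxybenzoyl}-3-[4-(benzyloxy)phenyl]prop-2-enoate (E/Z mixture) | CC(C)(C)OC(=O)C(=Cc1ccc(OCc2ccccc2)cc1)C(=O)c1c(O)c(-c2cc(C3OCCO3)ccc2OCc2ccccc2)c(OC)cc1OCc1ccccc1 | intermediate
11 | tert-butyl (2S)-5-(benzyloxy)-8-[2-(benzyloxy)-5-(1,3-dioxolan-2-yl)phenyl]-2-[4-(benzyloxy)phenyl]-7-methoxy-4-oxo-3,4-dihydro-2H-chromene-3-carboxylate (C3 epimers) | COc1cc(OCc2ccccc2)c2c(c1-c1cc(C3OCCO3)ccc1OCc1ccccc1)O[C@H](c1ccc(OCc3ccccc3)cc1)C(C(=O)OC(C)(C)C)C2=O | intermediate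
12 | (2S)-5-(benzyloxy)-8-[2-(benzyloxy)-5-(1,3-dioxolan-2-yl)phenyl]-2-[4-(benzyloxy)phenyl]-7-methoxy-2,3-dihydro-4H-chromen-4-one | COc1cc(OCc2ccccc2)c2c(c1-c1cc(C3OCCO3)ccc1OCc1ccccc1)O[C@H](c1ccc(OCc3ccccc3)cc1)CC2=O | intermediate
13 | 4-(benzyloxy)-3-[(2S)-5-(benzyloxy)-2-[4-(benzyloxy)phenyl]-7-methoxy-4-oxo-3,4-dihydro-2H-chromen-8-yl]benzaldehyde | COc1cc(OCc2ccccc2)c2c(c1-c1cc(C=O)ccc1OCc1ccccc1)O[C@H](c1ccc(OCc3ccccc3)cc1)CC2=O | intermediate
14 | 1-[2,4-bis(benzyloxy)-6-hydroxyphenyl]ethanone | CC(=O)c1c(O)cc(OCc2ccccc2)cc1OCc1ccccc1 | starting material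
15 | tert-butyl 3-[2,4-bis(benzyloxy)-6-hydroxyphenyl]-3-oxopropanoate | CC(C)(C)OC(=O)CC(=O)c1c(O)cc(OCc2ccccc2)cc1OCc1ccccc1 | intermediate
16 | tert-butyl 2-[2,4-bis(benzyloxy)-6-hydroxybenzoyl]-3-{4-(benzyloxy)-3-[(2S)-5-(benzyloxy)-2-[4-(benzyloxy)phenyl]-7-methoxy-4-oxo-3,4-dihydro-2H-chromen-8-yl]phenyl}prop-2-enoate (E/Z mixture) | CC(C)(C)OC(=O)C(=Cc1ccc(OCc2ccccc2)c(c1)-c1c(OC)cc(OCc2ccccc2)c2c1O[C@H](c1ccc(OCc3ccccc3)cc1)CC2=O)C(=O)c1c(O)cc(OCc2ccccc2)cc1OCc1ccccc1 | intermediate
17 | tert-butyl (2S)-5,7-bis(benzyloxy)-2-{4-(benzyloxy)-3-[(2S)-5-(benzyloxy)-2-[4-(benzyloxy)phenyl]-7-methoxy-4-oxo-3,4-dihydro-2H-chromen-8-yl]phenyl}-4-oxo-3,4-dihydro-2H-chromene-3-carboxylate (C3 epimers) | COc1cc(OCc2ccccc2)c2c(c1-c1cc([C@@H]3C(C(=O)OC(C)(C)C)C(=O)c4c(OCc5ccccc5)cc(OCc5ccccc5)cc4O3)ccc1OCc1ccccc1)O[C@H](c1ccc(OCc3ccccc3)cc1)CC2=O | intermediate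
18 | (2S)-5,7-bis(benzyloxy)-2-{4-(benzyloxy)-3-[(2S)-5-(benzyloxy)-2-[4-(benzyloxy)phenyl]-7-methoxy-4-oxo-3,4-dihydro-2H-chromen-8-yl]phenyl}-2,3-dihydro-4H-chromen-4-one | COc1cc(OCc2ccccc2)c2c(c1-c1cc([C@@H]3CC(=O)c4c(OCc5ccccc5)cc(OCc5ccccc5)cc4O3)ccc1OCc1ccccc1)O[C@H](c1ccc(OCc3ccccc3)cc1)CC2=O | intermediate
19 | (2S)-5,7-dihydroxy-2-{4-hydroxy-3-[(2S)-5-hydroxy-2-(4-hydroxyphenyl)-7-methoxy-4-oxo-3,4-dihydro-2H-chromen-8-yl]phenyl}-2,3-dihydro-4H-chromen-4-one | COc1cc(O)c2c(c1-c1cc([C@@H]3CC(=O)c4c(O)cc(O)cc4O3)ccc1O)O[C@H](c1ccc(O)cc1)CC2=O | target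

## Step count and risks

Total step count: 10. Longest linear sequence: 7 steps (steps 1, 2, 5, 6, 7, 9, 10, from 1 to 19). Steps 3 and 4 form a two-step branch that joins at step 5; step 8 is a one-step branch that joins at step 9.

Steps most likely to fail:

Step 9. The achiral piperidinium buffer may close ring C of unit 1 before the chiral catalyst engages, or face selection on the very large aryl group may be incomplete; either would lower the 2S to 2R ratio at the new centre. The fallback sets out from 13 and 14 and returns to the route at 18. It fixes the C2 configuration in a carbon–carbon bond formation and closes the ring by substitution instead of conjugate addition. Acetophenone 14 would be silylated twice (Me3SiOTf, Et3N, CH2Cl2, 0 °C) to {[1-{2,4-bis(benzyloxy)-6-[(trimethylsilyl)oxy]phenyl}ethenyl]oxy}(trimethyl)silane F1. A Mukaiyama aldol addition of F1 to 13, promoted by SiCl4 and a catalytic chiral bisphosphoramide Lewis base chosen for the R alcohol (CH2Cl2, −78 °C, then aqueous KF/NaHCO3), should give (2S)-5-(benzyloxy)-8-{2-(benzyloxy)-5-[(1R)-3-[2,4-bis(benzyloxy)-6-hydroxyphenyl]-1-hydroxy-3-oxopropyl]phenyl}-2-[4-(benzyloxy)phenyl]-7-methoxy-2,3-dihydro-4H-chromen-4-one F2. An intramolecular Mitsunobu etherification (PPh3, DIAD, THF, 0 °C) would then form the O1–C2 bond with inversion and give 18.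

Step 7. The phenol that must add is buried between the acyl group and the C3′ aryl ring, so C–O bond formation may be slow or poorly face-selective, and the aldehyde unveiled in hot acid may enter aldol side reactions. The fallback sets out from 7 and returns at 13. It sets C2 of unit 2 in a carbon–carbon bond formation far from the hindered phenol. Ketone 7 would be heated with N,N-dimethylformamide dimethyl acetal (toluene, 90 °C) to give (E)-1-{6-(benzyloxy)-3-[2-(benzyloxy)-5-(1,3-dioxolan-2-yl)phenyl]-2-hydroxy-4-methoxyphenyl}-3-(dimethylamino)prop-2-en-1-one F3. This should cyclise on silica gel or in AcOH, with loss of dimethylamine, to 5-(benzyloxy)-8-[2-(benzyloxy)-5-(1,3-dioxolan-2-yl)phenyl]-7-methoxy-4H-chromen-4-one F4. Asymmetric conjugate addition of 4-(benzyloxy)phenylboronic acid under Pd(OCOCF3)2 and the t-BuPyOx enantiomer that delivers the 2S adduct (NH4PF6, H2O, ClCH2CH2Cl, 60 °C) should give 12, which is hydrolysed (TsOH·H2O, THF/H2O, rt) to 13.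

Step 2. Iodination may occur at C5′ or twice, because both open ring positions are strongly activated. The fallback sets out from 1 and returns at 7. It uses the symmetry of 1 to remove the regiochemical question. Diol 1 would be iodinated with one equivalent of NIS, where C3′ and C5′ are equivalent, to give 1-(2,6-dihydroxy-3-iodo-4-methoxyphenyl)ethanone F5. Suzuki–Miyaura coupling with 6 under the conditions of step 5 would give 1-{3-[2-(benzyloxy)-5-(1,3-dioxolan-2-yl)phenyl]-2,6-dihydroxy-4-methoxyphenyl}ethanone F6. Monobenzylation (BnBr 1.0 equiv, K2CO3, acetone) should then take place at the accessible hydroxyl next to C5′–H and not at the one shielded by the aryl group, giving 7.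

## Further compounds

F1 | step 9 | {[1-{2,4-bis(benzyloxy)-6-[(trimethylsilyl)oxy]phenyl}ethenyl]oxy}(trimethyl)silane | C=C(O[Si](C)(C)C)c1c(O[Si](C)(C)C)cc(OCc2ccccc2)cc1OCc1ccccc1
F2 | step 9 | (2S)-5-(benzyloxy)-8-{2-(benzyloxy)-5-[(1R)-3-[2,4-bis(benzyloxy)-6-hydroxyphenyl]-1-hydroxy-3-oxopropyl]phenyl}-2-[4-(benzyloxy)phenyl]-7-methoxy-2,3-dihydro-4H-chromen-4-one | COc1cc(OCc2ccccc2)c2c(c1-c1cc([C@H](O)CC(=O)c3c(O)cc(OCc4ccccc4)cc3OCc3ccccc3)ccc1OCc1ccccc1)O[C@H](c1ccc(OCc3ccccc3)cc1)CC2=O
F3 | step 7 | (E)-1-{6-(benzyloxy)-3-[2-(benzyloxy)-5-(1,3-dioxolan-2-yl)phenyl]-2-hydroxy-4-methoxyphenyl}-3-(dimethylamino)prop-2-en-1-one | CN(C)/C=C/C(=O)c1c(O)c(-c2cc(C3OCCO3)ccc2OCc2ccccc2)c(OC)cc1OCc1ccccc1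
F4 | step 7 | 5-(benzyloxy)-8-[2-(benzyloxy)-5-(1,3-dioxolan-2-yl)phenyl]-7-methoxy-4H-chromen-4-one | COc1cc(OCc2ccccc2)c2c(c1-c1cc(C3OCCO3)ccc1OCc1ccccc1)occc2=O
F5 | step 2 | 1-(2,6-dihydroxy-3-iodo-4-methoxyphenyl)ethanone | CC(=O)c1c(O)cc(OC)c(I)c1O
F6 | step 2 | 1-{3-[2-(benzyloxy)-5-(1,3-dioxolan-2-yl)phenyl]-2,6-dihydroxy-4-methoxyphenyl}ethanone | CC(=O)c1c(O)cc(OC)c(-c2cc(C3OCCO3)ccc2OCc2ccccc2)c1O
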